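**Retrosynthetic overview**
1. Target numbering (bicyclo[3.2.1]oct-3-ene-2,8-dione): C1 = CH bridgehead, C2 = ring C=O, C3 = C–OMe, C4 = olefinic CH, C5 = allyl-bearing quaternary bridgehead, C6 = CHMe, C7 = CHAr, C8 = bridging C=O. The last operation is oxidation of a C2 carbinol to the ketone.
2. Key disconnection C4–C5: oxidative, palladium-mediated coupling of a C5 silyl enol ether (of the C8 ketone) with the CH2 terminus (C4) of a 2-methoxyallyl unit carried on C1. This one bond closes the six-membered ring (C1–C2–C3–C4–C5–C8) and the seven-membered ring (C1–C2–C3–C4–C5–C6–C7), creates quaternary C5 and leaves the C3=C4 methyl enol ether.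
3. Enabling feature: C5 is the α-carbon of the C8 ketone and C4 is the β-terminus of the C3=C4 enol ether, so C8(=O)–C5–C4=C3(OMe) is exactly the array that enolate–olefin insertion followed by β-hydride elimination leaves behind. C1 and C5 sit 1,3 across C8 on the cyclopentane ring (C1, C8, C5, C6, C7), so the tether can only close as the bridged bicycle.
4. The cyclization substrate is built on a cyclopentenone: C1–C2 by aldol addition to 2-methoxyacrolein; C6 methyl by conjugate addition anti to the C7 aryl group, which also delivers the C5 enol silane regiospecifically; C5 allyl by α-iodination/Stille coupling; C7 aryl by anti conjugate addition/elimination on (S)-4-silyloxycyclopentenone.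
5. Ring order: the five-membered ring comes with the starting material; the six- and seven-membered rings form together in the key step.

Key step: step 7

**Remarks and assumptions**
- Atom numbers C1–C8 always refer to the target skeleton defined above. Locants inside compound names are those of the compound named.
- Both enantiomers of 4-(tert-butyldimethylsilyloxy)cyclopent-2-en-1-one and a THF solution of 3,4-dimethoxyphenylmagnesium bromide are taken to be commercial.
- The carbinol carbon made in step 5 (future C2) is carried as a mixture of epimers, because it becomes a carbonyl in step 8.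

**Route**

Step 1
Reactants: 1 (S)-4-(tert-butyldimethylsilyloxy)cyclopent-2-en-1-one; 2 3,4-dimethoxyphenylmagnesium bromide
Product: 4 (S)-4-(3,4-dimethoxyphenyl)cyclopent-2-en-1-one, via trans-silyloxy ketone 3 (not isolated)
Conditions: 2 (1.5 equiv), CuBr·SMe2 (10 mol%), THF, −78 to −40 °C; aq. NH4Cl; then DBU, CH2Cl2, 0 °C
Reagents that add atoms: none
Why: Copper-catalysed conjugate addition of the aryl Grignard reagent should occur anti to the silyloxy group of 1, which sets the aryl-bearing stereocentre (future C7), and E1cB loss of silanol from the β-silyloxy ketone should then place the enone on the other side of the ring (conjugate addition–elimination).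

Step 2
Reactants: 4 (S)-4-(3,4-dimethoxyphenyl)cyclopent-2-en-1-one
Product: 5 (S)-4-(3,4-dimethoxyphenyl)-2-iodocyclopent-2-en-1-one
Conditions: iodine, pyridine, CH2Cl2, 0 °C to rt
Reagents that add atoms: iodine, [I][I]
Why: α-Iodination of the enone by pyridine conjugate addition, iodination of the resulting enolate and elimination (Baylis–Hillman-type addition–elimination) should leave the remote stereocentre untouched.

Step 3
Reactants: 5 (S)-4-(3,4-dimethoxyphenyl)-2-iodocyclopent-2-en-1-one
Product: 6 (S)-2-allyl-4-(3,4-dimethoxyphenyl)cyclopent-2-en-1-one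
Conditions: allylSnBu3, Pd2(dba)3 (2.5 mol%), AsPh3, CuI (10 mol%), NMP, rt
Reagents that add atoms: allyltributylstannane, C=CC[Sn](CCCC)(CCCC)CCCC
Why: Stille coupling of the α-iodoenone with the allylstannane should install the allyl group on the enone α-carbon (future C5) at room temperature, which is mild enough to avoid migration of the allyl double bond.

Step 4
Reactants: 7 methyl vinyl ether
Product: 10 2-methoxyprop-2-enal, via 1-methoxyvinyllithium 8 (not isolated), via lithium hemiaminal alkoxide 9 (not isolated)
Conditions: t-BuLi, THF, −78 to 0 °C; DMF, −78 °C; cold aq. NH4Cl, Et2O; used at once as a dried ethereal solution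
Reagents that add atoms: N,N-dimethylformamide, CN(C)C=O
Why: α-Lithiation of the enol ether and formylation of the vinyllithium with DMF (the tetrahedral adduct collapses only on work-up) should give the α-methoxy enal that supplies C2, C3 and C4.

Step 5
Reactants: 6 (S)-2-allyl-4-(3,4-dimethoxyphenyl)cyclopent-2-en-1-one; 10 2-methoxyprop-2-enal
Product: 13 (4R,5R)-2-allyl-4-(3,4-dimethoxyphenyl)-5-[2-methoxy-1-(trimethylsilyloxy)prop-2-en-1-yl]cyclopent-2-en-1-one (4,5-trans; both carbinol epimers), via lithium dienolate 11 (not isolated), via lithium aldolate 12 (not isolated)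
Conditions: LDA, THF, −78 °C (6 added to the base); 10, −78 °C; TMSCl, Et3N, −78 to −30 °C; pH 7 buffer
Reagents that add atoms: chlorotrimethylsilane, C[Si](C)(C)Cl
Why: Kinetic α'-deprotonation should give the cross-conjugated lithium enolate, which adds 1,2 to the aldehyde anti to the neighbouring aryl group (directed aldol addition, setting future C1 trans to C7), and silylation of the aldolate in the same flask blocks retro-aldol cleavage.

Step 6
Reactants: 13 (4R,5R)-2-allyl-4-(3,4-dimethoxyphenyl)-5-[2-methoxy-1-(trimethylsilyloxy)prop-2-en-1-yl]cyclopent-2-en-1-one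
Product: 14 (3R,4R,5R)-2-allyl-4-(3,4-dimethoxyphenyl)-3-methyl-5-[2-methoxy-1-(trimethylsilyloxy)prop-2-en-1-yl]-1-(trimethylsilyloxy)cyclopent-1-ene
Conditions: MeMgBr, CuBr·SMe2 (10 mol%), TMSCl, DMPU, THF, −78 °C; Et3N, pentane, cold aq. NaHCO3; used crude
Reagents that add atoms: methylmagnesium bromide, C[Mg]Br; chlorotrimethylsilane, C[Si](C)(C)Cl
Why: Copper-catalysed, silyl chloride-accelerated conjugate addition should deliver methyl to the enone β-carbon anti to the adjacent aryl group (setting C6 trans to C7) and trap the enolate as the trimethylsilyl enol ether, so that the nucleophilic carbon for step 7 is fixed at the allyl-bearing carbon.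

Step 7
Reactants: 14 (3R,4R,5R)-2-allyl-4-(3,4-dimethoxyphenyl)-3-methyl-5-[2-methoxy-1-(trimethylsilyloxy)prop-2-en-1-yl]-1-(trimethylsilyloxy)cyclopent-1-ene
Product: 16 (1R,5S,6R,7R)-5-allyl-7-(3,4-dimethoxyphenyl)-2-hydroxy-3-methoxy-6-methylbicyclo[3.2.1]oct-3-en-8-one (both C2 epimers), via bicyclic trimethylsilyl ether 15 (not isolated)
Conditions: Pd(OAc)2 (1.1 equiv), 2,6-di-tert-butylpyridine, MeCN, 25 °C; then TBAF, AcOH, THF, 0 °C
Reagents that add atoms: none
Why: Proposed new method: Pd(OAc)2 should transmetalate the regiodefined trimethylsilyl enol ether to a divalent-palladium enolate at C5, the tethered 2-methoxyalkene should then insert into the Pd–C5 bond with C5 bonding to the unsubstituted terminus C4, and β-hydride elimination of a C4–H from the C3-palladium species should return the C3=C4 methyl enol ether together with zerovalent palladium. The closest known reaction type is the palladium-mediated cycloalkenylation of silyl enol ethers with unactivated tethered olefins (the olefin-insertion variant of the Saegusa–Ito oxidation), which is established for bicyclo[3.2.1]octanones; what is new is the electron-rich 1,1-disubstituted enol ether as the olefin partner. The six-membered ring C1–C2–C3–C4–C5–C8 closes in the 6-endo-trig mode, and because C1 and C5 are already held 1,3 across C8 in the cyclopentane the same bond closes the seven-membered ring C1–C2–C3–C4–C5–C6–C7 as a bridge. The only new stereocentre, quaternary C5, is controlled by the tether: C4 can reach only the enolate face cis to the C1 side chain, so C5 follows from the C1 configuration set in step 5. The step needs C5 rather than C1 as the nucleophile (secured by the enol silane from step 6), endo rather than exo insertion (exo attack would have to occur at the fully substituted C3 and give a strained 7-norbornanone), and β-hydride elimination towards C4 rather than loss of the C2 silyloxy group (syn C4–H bonds are available and a silyl ether is a poor leaving group). The buffered fluoride treatment then only frees the C2 hydroxyl, and both carbinol epimers converge in step 8.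

Step 8
Reactants: 16 (1R,5S,6R,7R)-5-allyl-7-(3,4-dimethoxyphenyl)-2-hydroxy-3-methoxy-6-methylbicyclo[3.2.1]oct-3-en-8-one
Product: 17 Kadsurenin D [(1S,5S,6R,7R)-5-allyl-7-(3,4-dimethoxyphenyl)-3-methoxy-6-methylbicyclo[3.2.1]oct-3-ene-2,8-dione; aryl on the face of the C8 bridge, methyl on the face of the C2–C4 bridge]
Conditions: Dess–Martin periodinane, pyridine, CH2Cl2, 0 °C to rt
Reagents that add atoms: none
Why: Dess–Martin oxidation of the allylic C2 alcohol under buffered, non-nucleophilic conditions should give the ketone from both epimers without exposing the non-enolisable β-diketone to bases that could cause retro-Claisen cleavage.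

**Compound list**
1 | (S)-4-(tert-butyldimethylsilyloxy)cyclopent-2-en-1-one | O=C1C=C[C@@H](O[Si](C)(C)C(C)(C)C)C1 | starting material
2 | 3,4-dimethoxyphenylmagnesium bromide | COc1ccc([Mg]Br)cc1OC | starting material
3 | (3R,4S)-3-(3,4-dimethoxyphenyl)-4-(tert-butyldimethylsilyloxy)cyclopentan-1-one (3,4-trans) | O=C1C[C@H](c2ccc(OC)c(OC)c2)[C@@H](O[Si](C)(C)C(C)(C)C)C1 | intermediate
4 | (S)-4-(3,4-dimethoxyphenyl)cyclopent-2-en-1-one | O=C1C=C[C@@H](c2ccc(OC)c(OC)c2)C1 | intermediate
5 | (S)-4-(3,4-dimethoxyphenyl)-2-iodocyclopent-2-en-1-one | O=C1C(I)=C[C@@H](c2ccc(OC)c(OC)c2)C1 | intermediate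
6 | (S)-2-allyl-4-(3,4-dimethoxyphenyl)cyclopent-2-en-1-one | C=CCC1=C[C@@H](c2ccc(OC)c(OC)c2)CC1=O | intermediate
7 | methyl vinyl ether | C=COC | starting material
8 | 1-methoxyvinyllithium | [Li]C(=C)OC | intermediate
9 | lithium 1-(dimethylamino)-2-methoxyprop-2-en-1-olate | C=C(OC)C(O[Li])N(C)C | intermediate
10 | 2-methoxyprop-2-enal | C=C(OC)C=O | intermediate
11 | lithium dienolate of 6 (deprotonated at the CH2 next to the carbonyl) | C=CCC1=C[C@@H](c2ccc(OC)c(OC)c2)C=C1O[Li] | intermediate
12 | lithium aldolate: (4R,5R)-2-allyl-4-(3,4-dimethoxyphenyl)-5-(1-lithiooxy-2-methoxyprop-2-en-1-yl)cyclopent-2-en-1-one (carbinol epimers) | C=CCC1=C[C@@H](c2ccc(OC)c(OC)c2)[C@H](C(O[Li])C(OC)=C)C1=O | intermediate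
13 | (4R,5R)-2-allyl-4-(3,4-dimethoxyphenyl)-5-[2-methoxy-1-(trimethylsilyloxy)prop-2-en-1-yl]cyclopent-2-en-1-one (4,5-trans; carbinol epimers) | C=CCC1=C[C@@H](c2ccc(OC)c(OC)c2)[C@H](C(O[Si](C)(C)C)C(OC)=C)C1=O | intermediate
14 | (3R,4R,5R)-2-allyl-4-(3,4-dimethoxyphenyl)-3-methyl-5-[2-methoxy-1-(trimethylsilyloxy)prop-2-en-1-yl]-1-(trimethylsilyloxy)cyclopent-1-ene (3,4-trans, 4,5-trans; carbinol epimers) | C=C(OC)C(O[Si](C)(C)C)[C@@H]1C(O[Si](C)(C)C)=C(CC=C)[C@H](C)[C@H]1c1ccc(OC)c(OC)c1 | intermediate
15 | (1R,5S,6R,7R)-5-allyl-7-(3,4-dimethoxyphenyl)-3-methoxy-6-methyl-2-(trimethylsilyloxy)bicyclo[3.2.1]oct-3-en-8-one (C2 epimers) | C=CC[C@]12C=C(OC)C(O[Si](C)(C)C)[C@H](C1=O)[C@H](c1ccc(OC)c(OC)c1)[C@H]2C | intermediate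
16 | (1R,5S,6R,7R)-5-allyl-7-(3,4-dimethoxyphenyl)-2-hydroxy-3-methoxy-6-methylbicyclo[3.2.1]oct-3-en-8-one (C2 epimers) | C=CC[C@]12C=C(OC)C(O)[C@H](C1=O)[C@H](c1ccc(OC)c(OC)c1)[C@H]2C | intermediate
17 | Kadsurenin D, (1S,5S,6R,7R)-5-allyl-7-(3,4-dimethoxyphenyl)-3-methoxy-6-methylbicyclo[3.2.1]oct-3-ene-2,8-dione | C=CC[C@]12C=C(OC)C(=O)[C@H](C1=O)[C@H](c1ccc(OC)c(OC)c1)[C@H]2C | target

**Step count**
Total step count: 8 (seven in the main line plus step 4 for the aldehyde 10).
Longest linear sequence: 7 steps (steps 1, 2, 3, 5, 6, 7, 8).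

**Steps most likely to fail, with fallbacks**

1. Step 7 (key step, proposed new method). What may go wrong: insertion in the exo sense at the methoxy-bearing olefin carbon; loss of the C2 silyloxy group by β-alkoxide elimination from the C3-palladium intermediate; or simple Saegusa-type dehydrogenation of the enolate outrunning olefin insertion. The fallback closes the same C4–C5 bond by a tin-hydride radical cyclization and restores the C3=C4 double bond afterwards; it sets out from 14 and returns to the route at 17. NBS in THF at −78 °C should convert the enol silane of 14 into the tertiary α-bromo ketone F1. Slow addition of Bu3SnH/AIBN in benzene at 80 °C should generate the electrophilic α-keto radical at C5, which adds 6-endo to the CH2 terminus of the electron-rich enol ether (polarity-matched, giving a tertiary α-alkoxy radical) and after hydrogen transfer gives the saturated bicyclic silyl ether F2. TBAF/AcOH should free the alcohol F3, and Dess–Martin oxidation should give the saturated 3-methoxy-2,8-dione F4. Only C3 of F4 can enolise, because C1 and C5 are bridgeheads, so TMSOTf/Et3N should give the single silyl enol ether F5. Saegusa–Ito oxidation of F5 with Pd(OAc)2 in MeCN should then introduce the C3=C4 double bond and give 17.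

2. Step 5. What may go wrong: competing γ-deprotonation at the benzylic ring carbon (erosion of enantiopurity through the fully conjugated dienolate); Michael self-condensation of the enolate with unreacted enone; polymerisation of the sensitive enal; or retro-aldol cleavage before the aldolate is silylated. The fallback replaces α'-deprotonation of an enone by regiocontrol through a removable selenium group; it sets out from 6 and rejoins the route at 14. Copper-catalysed addition of MeMgBr to 6 with TMSCl trapping should give the trimethylsilyl enol ether F6 with methyl trans to aryl. PhSeCl in CH2Cl2 at −78 °C should give the α-phenylselanyl ketone F7, whose fully substituted α-carbon leaves only the CH2 position enolisable. LDA, then aldehyde 10, then TMSCl should give the aldol silyl ether F8, with the side chain anti to the aryl group. SmI2 in THF at −78 °C should cleave the C–Se bond reductively to the regiodefined samarium enolate, which TMSCl/Et3N traps as 14.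

3. Step 3. What may go wrong: slow transmetalation of the allylstannane, migration of the allyl double bond into conjugation with the enone, or protodeiodination. The fallback uses a thiolate as a temporary conjugate-addition handle in place of cross-coupling; it sets out from 4 and returns at 6, so that step 2 is not needed. Lithium thiophenolate (PhSH, n-BuLi) in THF/DMPU at −78 °C should add to the enone, and the resulting enolate should be alkylated in the same flask with allyl bromide to give the β-phenylsulfanyl ketone F9. DBU in CH2Cl2 should then expel thiophenolate by E1cB elimination and regenerate the enone as 6.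

**Further compounds**
F1 | step 7 | 2-allyl-2-bromo-4-(3,4-dimethoxyphenyl)-3-methyl-5-[2-methoxy-1-(trimethylsilyloxy)prop-2-en-1-yl]cyclopentan-1-one (ring carbons 3, 4, 5 as in 14; bromide epimers) | C=CCC1(Br)C(=O)[C@@H](C(O[Si](C)(C)C)C(OC)=C)[C@H](c2ccc(OC)c(OC)c2)[C@H]1C
F2 | step 7 | 5-allyl-7-(3,4-dimethoxyphenyl)-3-methoxy-6-methyl-2-(trimethylsilyloxy)bicyclo[3.2.1]octan-8-one (C1, C5, C6, C7 as in 15; C2 and C3 epimers) | C=CC[C@]12CC(OC)C(O[Si](C)(C)C)[C@H](C1=O)[C@H](c1ccc(OC)c(OC)c1)[C@H]2C
F3 | step 7 | 5-allyl-7-(3,4-dimethoxyphenyl)-2-hydroxy-3-methoxy-6-methylbicyclo[3.2.1]octan-8-one (C2 and C3 epimers) | C=CC[C@]12CC(OC)C(O)[C@H](C1=O)[C@H](c1ccc(OC)c(OC)c1)[C@H]2C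
F4 | step 7 | 5-allyl-7-(3,4-dimethoxyphenyl)-3-methoxy-6-methylbicyclo[3.2.1]octane-2,8-dione (C3 epimers) | C=CC[C@]12CC(OC)C(=O)[C@H](C1=O)[C@H](c1ccc(OC)c(OC)c1)[C@H]2C
F5 | step 7 | 5-allyl-7-(3,4-dimethoxyphenyl)-3-methoxy-6-methyl-2-(trimethylsilyloxy)bicyclo[3.2.1]oct-2-en-8-one | C=CC[C@]12CC(OC)=C(O[Si](C)(C)C)[C@H](C1=O)[C@H](c1ccc(OC)c(OC)c1)[C@H]2C
F6 | step 5 | (3R,4S)-2-allyl-4-(3,4-dimethoxyphenyl)-3-methyl-1-(trimethylsilyloxy)cyclopent-1-ene (3,4-trans) | C=CCC1=C(O[Si](C)(C)C)C[C@H](c2ccc(OC)c(OC)c2)[C@H]1C
F7 | step 5 | 2-allyl-4-(3,4-dimethoxyphenyl)-3-methyl-2-(phenylselanyl)cyclopentan-1-one (3,4-trans as in F6; selenide epimers) | C=CCC1([Se]c2ccccc2)C(=O)C[C@H](c2ccc(OC)c(OC)c2)[C@H]1C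
F8 | step 5 | 2-allyl-4-(3,4-dimethoxyphenyl)-3-methyl-5-[2-methoxy-1-(trimethylsilyloxy)prop-2-en-1-yl]-2-(phenylselanyl)cyclopentan-1-one (ring carbons 3, 4, 5 as in 14; selenide and carbinol epimers) | C=CCC1([Se]c2ccccc2)C(=O)[C@@H](C(O[Si](C)(C)C)C(OC)=C)[C@H](c2ccc(OC)c(OC)c2)[C@H]1C
F9 | step 3 | 2-allyl-4-(3,4-dimethoxyphenyl)-3-(phenylsulfanyl)cyclopentan-1-one (aryl-bearing carbon as in 4; other two ring stereocentres as mixtures) | C=CCC1C(Sc2ccccc2)[C@@H](c2ccc(OC)c(OC)c2)CC1=O
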